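**Retrosynthetic overview**
1. Target ⇐ 2,3‑epoxide of the endocyclic enol ether (a 3,4‑dihydro‑2H‑pyran): epoxide‑to‑allylic‑alcohol isomerisation unveils the exocyclic enol ether and sets the carbinol centre from the CHBr centre.
2. Dihydropyran (oxane ring, formed second) ⇐ γ,δ‑unsaturated methyl ketone, by asymmetric epoxidation of the prenyl group, SN2 bromide opening and cyclodehydration.
3. That ketone ⇐ cyclohexenylacetone, by copper hydride reduction (sets the ring CH centre against the pre‑installed trans‑bromochloride) and prenylation.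
4. Cyclohexenylacetone ⇐ acetylcyclohexene, by one‑carbon insertion with 1,2‑shift of the cyclohexenyl group (key skeletal rearrangement; it moves the ring onto the future carbinol carbon).
5. Acetylcyclohexene bromochloride ⇐ isoprene + but‑3‑yn‑2‑one (Diels–Alder; carbocycle formed first), then asymmetric epoxidation and HBr/SOCl2.

Assumption: the D‑fructose‑derived ketone gives the usual facial sense (R at the CH carbon of trisubstituted alkenes); if not, the two ketone enantiomers used in steps 2 and 6 are exchanged.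

**Step 1**
Reactants: 1 2-methylbuta-1,3-diene (isoprene); 2 but-3-yn-2-one
Product: 3 1-(4-methylcyclohexa-1,4-dien-1-yl)ethan-1-one
Conditions: EtAlCl2 (0.2 equiv), CH2Cl2, −40 → 0 °C
Reagents that add atoms: none
Why: Lewis‑acid‑catalysed Diels–Alder cycloaddition of the alkynone with the 2‑substituted diene gives the 1,4 ("para") cyclohexadiene, whose electron‑rich trisubstituted alkene and acceptor‑substituted alkene are electronically differentiated, and no stereocentre is formed.

**Step 2**
Reactants: 3 1-(4-methylcyclohexa-1,4-dien-1-yl)ethan-1-one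
Product: 4 1-[(1R,6S)-6-methyl-7-oxabicyclo[4.1.0]hept-3-en-3-yl]ethan-1-one
Conditions: 1,2:4,5-di-O-isopropylidene-β-D-erythro-hexo-2,3-diulo-2,6-pyranose (0.3 equiv), KHSO5 (as 2KHSO5·KHSO4·K2SO4), K2CO3, Bu4NHSO4, MeCN/CH2(OMe)2/aq. buffer pH 10.5, −10 °C
Reagents that add atoms: KHSO5 (potassium peroxymonosulfate), [K+].[O-]S(=O)(=O)OO
Why: Shi asymmetric epoxidation, in which the electrophilic chiral dioxirane attacks only the electron‑rich trisubstituted alkene of the achiral diene (the enone alkene is inert) and, through the spiro transition state that gives (R) at the CH carbon of trisubstituted cyclohexenes, sets both ring stereocentres as (1R,6S) under catalyst control.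

**Step 3**
Reactants: 4 1-[(1R,6S)-6-methyl-7-oxabicyclo[4.1.0]hept-3-en-3-yl]ethan-1-one
Product: 6 1-[(4S,5S)-5-bromo-4-chloro-4-methylcyclohex-1-en-1-yl]ethan-1-one, via bromohydrin 5 (not isolated)
Conditions: HBr (1.05 equiv, CH2Cl2), −78 °C; then pyridine (2.5 equiv), SOCl2 (1.3 equiv), −78 → 0 °C
Reagents that add atoms: hydrogen bromide, Br; thionyl chloride, O=S(Cl)Cl
Why: HBr opens the epoxide trans‑diaxially at the tertiary carbon (Markovnikov, inversion), and the derived chlorosulfite ionises with anchimeric help of the anti bromine to a bromonium ion that chloride opens at the tertiary carbon, so that a stereospecific 1,2‑bromine transposition on a ring without a conformational anchor gives the trans (4S,5S) bromochloride (epoxide to vicinal dihalide conversion with neighbouring‑group participation).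

**Step 4**
Reactants: 6 1-[(4S,5S)-5-bromo-4-chloro-4-methylcyclohex-1-en-1-yl]ethan-1-one; 7 (diazomethyl)trimethylsilane
Product: 9 1-[(4S,5S)-5-bromo-4-chloro-4-methylcyclohex-1-en-1-yl]propan-2-one, via α-silyl ketone 8 (not isolated)
Conditions: Sc(OTf)3 (10 mol %), CH2Cl2, −78 → −30 °C; then 1 M HCl, THF, 0 °C
Reagents that add atoms: none
Why: Proposed new method: Sc(OTf)3 activation of the enone carbonyl directs 1,2‑attack of the diazo carbon (dipolar addition to the α‑branched C=C being slow at −78 °C), and the β‑oxido diazonium collapses by antiperiplanar 1,2‑shift of the cyclohexenyl group, whose sp2 carbon migrates with π‑participation far faster than methyl, with loss of N2, so that the new carbon is inserted between carbonyl and ring and acid then cleaves the α‑silyl ketone to the β,γ‑enone without touching the stereocentres; the closest known reaction type is the Lewis‑acid‑promoted Tiffeneau–Demjanov‑type (Büchner–Curtius–Schlotterbeck) homologation of saturated and aryl ketones with (trimethylsilyl)diazomethane, not yet shown on conjugated cycloalkenyl methyl ketones.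

**Step 5**
Reactants: 9 1-[(4S,5S)-5-bromo-4-chloro-4-methylcyclohex-1-en-1-yl]propan-2-one; 10 1-bromo-3-methylbut-2-ene
Product: 13 3-[(1S,3S,4S)-3-bromo-4-chloro-4-methylcyclohexyl]-6-methylhept-5-en-2-one (1:1 at C3), via conjugated enone 11 (not isolated), via enol silane 12 (not isolated)
Conditions: CuCl (5 mol %), NaOtBu (10 mol %), rac-2,2'-bis(diphenylphosphino)-1,1'-binaphthyl (5 mol %), PhMe2SiH (1.3 equiv), toluene, 0 °C → rt; then Bu4N[Ph3SiF2] (1.2 equiv), CH2Cl2, −20 °C → rt
Reagents that add atoms: none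
Why: The alkoxide equilibrates the β,γ‑enone with its conjugated exocyclic isomer, copper hydride conjugate reduction (1,4‑hydrosilylation) delivers hydride to the ring carbon from the equatorial side opposite the axial ring bromine of the diaxial bromochloride chair so that the side chain ends cis to bromine as (1S), and the regiodefined enol silane is unmasked by fluoride and C‑alkylated by prenyl bromide (one‑pot reductive alkylation), the new chain centre being inconsequential.

**Step 6**
Reactants: 13 3-[(1S,3S,4S)-3-bromo-4-chloro-4-methylcyclohexyl]-6-methylhept-5-en-2-one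
Product: 14 3-[(1S,3S,4S)-3-bromo-4-chloro-4-methylcyclohexyl]-4-[(2S)-3,3-dimethyloxiran-2-yl]butan-2-one
Conditions: 1,2:4,5-di-O-isopropylidene-β-L-erythro-hexo-2,3-diulo-2,6-pyranose (0.3 equiv), KHSO5 (as 2KHSO5·KHSO4·K2SO4), K2CO3, Bu4NHSO4, MeCN/CH2(OMe)2/aq. buffer pH 10.5, 0 °C
Reagents that add atoms: KHSO5 (potassium peroxymonosulfate), [K+].[O-]S(=O)(=O)OO
Why: Shi asymmetric epoxidation with the enantiomeric ketone catalyst oxidises the only remaining alkene and sets the (2S)-oxirane centre under catalyst control, independent of the remote ring stereocentres.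

**Step 7**
Reactants: 14 3-[(1S,3S,4S)-3-bromo-4-chloro-4-methylcyclohexyl]-4-[(2S)-3,3-dimethyloxiran-2-yl]butan-2-one
Product: 16 (3R)-3-bromo-5-[(1S,3S,4S)-3-bromo-4-chloro-4-methylcyclohexyl]-2,2,6-trimethyl-3,4-dihydro-2H-pyran, via lactol 15 (not isolated)
Conditions: Li2NiBr4 (2 equiv), THF, 0 °C → rt, H2O quench; then pyridinium p-toluenesulfonate (10 mol %), 4 Å MS, benzene, 60 °C
Reagents that add atoms: Li2NiBr4 (dilithium tetrabromonickelate), [Li+].[Li+].[Ni+2].[Br-].[Br-].[Br-].[Br-]
Why: Soft bromide opens the trisubstituted epoxide by SN2 attack at the less substituted carbon with inversion to give the (R)-bromide, the tertiary alkoxide adds to the ketone to close the six‑membered lactol, and acid‑catalysed dehydration gives the more substituted endocyclic enol ether, which erases the uncontrolled chain centre.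

**Step 8**
Reactants: 16 (3R)-3-bromo-5-[(1S,3S,4S)-3-bromo-4-chloro-4-methylcyclohexyl]-2,2,6-trimethyl-3,4-dihydro-2H-pyran
Product: 18 (3S,5R)-5-bromo-3-[(1S,3S,4S)-3-bromo-4-chloro-4-methylcyclohexyl]-6,6-dimethyl-2-methylideneoxan-3-ol, via enol ether epoxide 17 (not isolated)
Conditions: dimethyldioxirane (1.1 equiv, acetone), CH2Cl2, −78 °C; then Et3N (2 equiv), −78 → 0 °C; filtration through basic alumina
Reagents that add atoms: dimethyldioxirane, CC1(C)OO1
Why: Dimethyldioxirane epoxidises the electron‑rich tetrasubstituted enol ether on the face opposite the ring bromine, and the labile acetal epoxide opens at the anomeric C–O bond to an oxocarbenium alkoxide that loses a proton from the adjacent methyl group (epoxide to allylic alcohol isomerisation), which sets the tertiary carbinol as (3S) trans to bromine and unveils the exocyclic enol ether.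

**Compound list**
1 | 2-methylbuta-1,3-diene (isoprene) | C=CC(C)=C | starting material
2 | but-3-yn-2-one | CC(=O)C#C | starting material
3 | 1-(4-methylcyclohexa-1,4-dien-1-yl)ethan-1-one | CC(=O)C1=CCC(C)=CC1 | intermediate
4 | 1-[(1R,6S)-6-methyl-7-oxabicyclo[4.1.0]hept-3-en-3-yl]ethan-1-one | CC(=O)C1=CC[C@]2(C)O[C@@H]2C1 | intermediate
5 | 1-[(4R,5R)-4-bromo-5-hydroxy-4-methylcyclohex-1-en-1-yl]ethan-1-one | CC(=O)C1=CC[C@@](C)(Br)[C@H](O)C1 | intermediate
6 | 1-[(4S,5S)-5-bromo-4-chloro-4-methylcyclohex-1-en-1-yl]ethan-1-one | CC(=O)C1=CC[C@](C)(Cl)[C@@H](Br)C1 | intermediate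
7 | (diazomethyl)trimethylsilane | C[Si](C)(C)C=[N+]=[N-] | starting material
8 | 1-[(4S,5S)-5-bromo-4-chloro-4-methylcyclohex-1-en-1-yl]-1-(trimethylsilyl)propan-2-one (epimers at C1 of the chain) | CC(=O)C([Si](C)(C)C)C1=CC[C@](C)(Cl)[C@@H](Br)C1 | intermediate
9 | 1-[(4S,5S)-5-bromo-4-chloro-4-methylcyclohex-1-en-1-yl]propan-2-one | CC(=O)CC1=CC[C@](C)(Cl)[C@@H](Br)C1 | intermediate
10 | 1-bromo-3-methylbut-2-ene (prenyl bromide) | CC(C)=CCBr | starting material
11 | 1-[(3S,4S)-3-bromo-4-chloro-4-methylcyclohexylidene]propan-2-one (E/Z mixture) | CC(=O)C=C1CC[C@](C)(Cl)[C@@H](Br)C1 | intermediate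
12 | {[1-[(1S,3S,4S)-3-bromo-4-chloro-4-methylcyclohexyl]prop-1-en-2-yl]oxy}(dimethyl)phenylsilane (E/Z mixture) | CC(O[Si](C)(C)c1ccccc1)=C[C@H]1CC[C@](C)(Cl)[C@@H](Br)C1 | intermediate
13 | 3-[(1S,3S,4S)-3-bromo-4-chloro-4-methylcyclohexyl]-6-methylhept-5-en-2-one (C3 epimers) | CC(=O)C(CC=C(C)C)[C@H]1CC[C@](C)(Cl)[C@@H](Br)C1 | intermediate
14 | 3-[(1S,3S,4S)-3-bromo-4-chloro-4-methylcyclohexyl]-4-[(2S)-3,3-dimethyloxiran-2-yl]butan-2-one (C3 epimers) | CC(=O)C(C[C@@H]1OC1(C)C)[C@H]1CC[C@](C)(Cl)[C@@H](Br)C1 | intermediate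
15 | (5R)-5-bromo-3-[(1S,3S,4S)-3-bromo-4-chloro-4-methylcyclohexyl]-2,6,6-trimethyloxan-2-ol (mixture at C2 and C3) | CC1(O)OC(C)(C)[C@H](Br)CC1[C@H]1CC[C@](C)(Cl)[C@@H](Br)C1 | intermediate
16 | (3R)-3-bromo-5-[(1S,3S,4S)-3-bromo-4-chloro-4-methylcyclohexyl]-2,2,6-trimethyl-3,4-dihydro-2H-pyran | CC1=C([C@H]2CC[C@](C)(Cl)[C@@H](Br)C2)C[C@@H](Br)C(C)(C)O1 | intermediate
17 | (1S,4R,6S)-4-bromo-6-[(1S,3S,4S)-3-bromo-4-chloro-4-methylcyclohexyl]-1,3,3-trimethyl-2,7-dioxabicyclo[4.1.0]heptane | C[C@]12OC(C)(C)[C@H](Br)C[C@]1(O2)[C@H]1CC[C@](C)(Cl)[C@@H](Br)C1 | intermediate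
18 | (3S,5R)-5-bromo-3-[(1S,3S,4S)-3-bromo-4-chloro-4-methylcyclohexyl]-6,6-dimethyl-2-methylideneoxan-3-ol | C=C1OC(C)(C)[C@H](Br)C[C@]1(O)[C@H]1CC[C@](C)(Cl)[C@@H](Br)C1 | target

**Totals**
Total step count: 8. Longest linear sequence: 8 steps (from 1 and 2).

**Three steps most likely to fail**

Step 4 (the proposed new homologation). The diazo carbon may add in conjugate fashion (pyrazoline or cyclopropane), or methyl may migrate. The fallback uses known chemistry and sets out from 6. (Phenylselanyl)methyllithium, made from bis(phenylselanyl)methane and nBuLi in THF at −78 °C, adds 1,2 to the enone and gives the β‑hydroxy selenide 2-[(4S,5S)-5-bromo-4-chloro-4-methylcyclohex-1-en-1-yl]-1-(phenylselanyl)propan-2-ol F1. Se‑methylation with MeOSO2CF3 in CH2Cl2 with 2,6‑di‑tert‑butylpyridine, then warming, triggers the selenonium semipinacol rearrangement (Krief homologation) with the same 1,2‑alkenyl shift. This delivers 9, where the route is rejoined.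

Step 7 (bromide opening and cyclodehydration). Bromide may attack the tertiary carbon, or the ketone oxygen may intercept the epoxide. The fallback sets out from 14. Anhydrous HBr in CH2Cl2 at −78 °C opens the epoxide at the tertiary carbon, and the secondary alcohol closes onto the ketone to give the five‑membered lactol (5S)-5-(2-bromopropan-2-yl)-3-[(1S,3S,4S)-3-bromo-4-chloro-4-methylcyclohexyl]-2-methyloxolan-2-ol F2. ZnBr2 (cat.) with pyridinium p‑toluenesulfonate and 4 Å sieves in CH2Cl2 at 40 °C then expands the oxolane to the oxane through the oxygen‑bridged cation. Bromide returns at the secondary carbon with the same inversion sense, and dehydration gives 16, where the route is rejoined.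

Step 8 (enol ether epoxidation and isomerisation). The oxocarbenium alkoxide may instead shift the cyclohexyl group back to give the ring ketone, or face selectivity may be incomplete. The fallback sets out from 16. Photooxygenation (O2, tetraphenylporphyrin, visible light, CH2Cl2, −78 °C) effects a Schenck ene reaction that avoids the cationic intermediate and gives the allylic hydroperoxide (3S,5R)-5-bromo-3-[(1S,3S,4S)-3-bromo-4-chloro-4-methylcyclohexyl]-3-hydroperoxy-6,6-dimethyl-2-methylideneoxane F3. Reduction with PPh3 at −78 → 0 °C gives 18 directly.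

**Further compounds**
F1 | step 4 | 2-[(4S,5S)-5-bromo-4-chloro-4-methylcyclohex-1-en-1-yl]-1-(phenylselanyl)propan-2-ol | CC(O)(C[Se]c1ccccc1)C1=CC[C@](C)(Cl)[C@@H](Br)C1
F2 | step 7 | (5S)-5-(2-bromopropan-2-yl)-3-[(1S,3S,4S)-3-bromo-4-chloro-4-methylcyclohexyl]-2-methyloxolan-2-ol | CC1(O)O[C@H](C(C)(C)Br)CC1[C@H]1CC[C@](C)(Cl)[C@@H](Br)C1
F3 | step 8 | (3S,5R)-5-bromo-3-[(1S,3S,4S)-3-bromo-4-chloro-4-methylcyclohexyl]-3-hydroperoxy-6,6-dimethyl-2-methylideneoxane | C=C1OC(C)(C)[C@H](Br)C[C@]1(OO)[C@H]1CC[C@](C)(Cl)[C@@H](Br)C1
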